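We have no rate constants, so we read one time constant off the runs and reckon in fractions of the charge.

| flask | starting material | partner | second substrate | remark | time |
|---|---|---|---|---|---|
| dawn | 0.10 M | 0.15 M | 0.10 M | run made earlier |  |
| spring | 0.10 M | 0.15 M | 0.050 M | run made earlier |  |
| dusk | 0.10 M | 0.15 M | 0.075 M | run made earlier |  |
| summer | 0.20 M | 0.15 M | 0.10 M | run made earlier |  |
| amber | 0.10 M | 0.150 M | 0.100 M | a closed flask charged with all of it at once and left for 3.0 d | 3.0 d |
| red | 0.10 M | 0.150 M | 0.100 M (fed, over 2.40 d) | all but second substrate at the start; second substrate goes in evenly over 2.40 d, the run ends at 3.0 d | 3.0 d |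
| green | 0.10 M (fed, over 2.40 d) | 0.150 M | 0.100 M | all but starting material at the start; starting material goes in evenly over 2.40 d, the run ends at 3.0 d | 3.0 d |
| blue | 0.10 M | 0.150 M | 0.100 M | one stirred flow tank at steady state, fed with the mixture as stated, mean residence time 3.0 d |  |

| run | time / d | target / % |
|---|---|---|
| dawn | 0.250 | 20.1 |
| dawn | 0.833 | 24.7 |
| dawn | 1.25 | 24.4 |
| dawn | 2.00 | 24.6 |
| dawn | 3.00 | 24.7 |
| spring | 0.208 | 20.0 |
| spring | 0.333 | 22.7 |
| spring | 0.625 | 25.5 |
| spring | 1.25 | 25.4 |
| spring | 2.50 | 24.2 |
| dusk | 0.208 | 19.0 |
| dusk | 0.625 | 25.2 |
| dusk | 1.04 | 24.7 |
| dusk | 1.67 | 25.3 |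
| dusk | 2.50 | 25.3 |
| summer | 0.208 | 17.5 |
| summer | 0.333 | 19.3 |
| summer | 0.625 | 20.6 |
| summer | 1.25 | 20.1 |
| summer | 2.50 | 19.4 |

(standard deviation of a reading: 0.5 percentage points)

- the stated concentrations are those of everything mixed, before any reaction; amounts are the same in each set-up
- the feed brings no volume worth counting
- the earlier runs were made in a closed, stirred flask

1. the set-up with the highest amount of target at the outlet or at the end, in percent of the starting material put in ("none" if the first two lie within 2 percentage points) (amber / red / green / blue / none)
2. amount of target at the outlet or at the end, in percent of the starting material put in, amber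
3. amount of target at the outlet or at the end, in percent of the starting material put in, red
4. amount of target at the outlet or at the end, in percent of the starting material put in, green
5. amount of target at the outlet or at the end, in percent of the starting material put in, blue

Dawn has the charges of amber and stops moving: its last readings average y∞ = 24.6% of the charge. Taking the approach as one exponential, its first reading gives

τ = 0.250 d / ln(24.6% / (24.6% − 20.1%)) = 0.147 d

We call τ the settling time of the target; it is a reading and carries the scatter of 0.5 percentage points.

Our bench rule for these flasks: after 3 settling times, the target in a closed flask stands near the plateau of dawn, provided the totals are those of dawn. Amber, red and green hold the same totals as dawn, and the feeds stop with a tail left: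

(t − t_feed) / τ = 4.08

That tail is longer than 3 settling times, so we put amber, red and green at 24.6%.

Blue is the border of the rule. Its outlet mixes parcels of every age, so a ratio of 20.4 between residence time and settling time does not clear the shortfall exponentially. We solve both ends and join them. A short stay gives y∞·θ/τ, a long stay gives y∞, and together:

y = y∞ · θ / (θ + τ) = 23.4%

Our top two lie within 2 points, so our verdict is none.

The forecast reads the runs differently, as “a second-order self-loss of starting material competes with first-order channels”. It gives amber 24.9%, red 24.8%, green 33%, blue 31.8%, verdict none. We part from it on green and blue.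

The flasks give amber 24.8%, red 24.8%, green 24.5%, blue 23.0%, verdict none.

    starting material + partner ⇌ target (K = 13.0 /M, k = 0.460 /M/h)
    second substrate + partner ⇌ second product (K = 1.40 /M, k = 0.340 /M/h)
    target ⇌ isomer of the product (K = 1.90, k = 0.100 /h)

Red shows the largest single effect: with the exchange of target and isomer of the product taken away, red ends at 53.0% instead of 24.8%, a rise that makes up 38% of what is missing. Amber ends with 45.7% of its charge as isomer of the product, and red stands at 24.9% after 30.0 d, which is thermodynamic control in the usual term. Slow dosing does not raise green, which stands at 24.5% with it and 24.8% without it, after a tail of 4.08 settling times. On blue, the settling time of 0.147 d gives 23.4%, and the tank gives 23.0%.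

(All runs were computed for an exercise.)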